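1. How does c(target) after 80 min run as the substrate charge climbs from 0.0020 M to 0.20 M at 1.10 equiv of reagent?

| flask | substrate | reagent in the second phase | remark | time | volume of the second phase over the first |
|---|---|---|---|---|---|
| dusk | 0.0020 M | 1.7 equiv | run made earlier |  |  |
| alpha | 0.0020 M | 1.10 equiv |  | 80 min | 1.0 |
| gamma | 0.0060 M | 1.10 equiv |  | 80 min | 1.0 |
| epsilon | 0.020 M | 1.10 equiv |  | 80 min | 1.0 |
| beta | 0.060 M | 1.10 equiv |  | 80 min | 1.0 |
| theta | 0.20 M | 1.10 equiv |  | 80 min | 1.0 |

dusk run (percent of the substrate charged)

| time / min | target / % |
|---|---|
| 3.00 | 0 |
| 10.0 | 2.1 |
| 15.0 | 2.5 |
| 25.0 | 4.3 |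
| 40.0 | 5.2 |
| 50.0 | 5.7 |

(scatter of a reading: 0.5 percentage points)

- a species is counted by the substrate in it: one side product counts as two
- in the second phase: reagent in the second phase; everything else is in the first
- charges count per volume of the first phase; a concentration in a rate is the amount of a species over the volume of its own phase; every rate counts per litre of the first phase
- on the list of suspects stand: reagent in the reaction phase + target -> over-reacted product; reagent in the reaction phase <-> dormant form; substrate + target -> side product; substrate + reagent in the reaction phase <-> target; reagent in the reaction phase <-> reagent in the second phase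
- the earlier runs hold the two phases in the same ratio of volumes as the flask asked about
- "hardly changes" means that all values lie within two and a half points (for a concentration: within two and a half percent of the largest)

- [target] at the end for alpha, gamma, epsilon, beta, theta, in this order
- how the row runs (rises, then falls / falls, then rises / rises all the way / falls all the way / hardly changes)

2. The dusk run supplies the speed of the first step in two ways, from different readings. The early slope, 2.1% at 10.0 min, gives 0.00210 min⁻¹ of the charge.

3. The levelling gives the second way. Taking the last reading, 5.7%, as the level, target passes the midpoint of its climb, 2.85%, between 15.0 min and 25.0 min, at about 16.9 min, and this time is read as a half-life. A curve relaxing with that half-life starts at 0.00233 min⁻¹. The gap of 11.0% is smaller than the 23.8% scatter of the early reading, so the speed is trusted. What the levelling means stays open: target returning to substrate, reagent going dormant and target being consumed all stand on the list of suspects, and the dusk readings do not tell them apart.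

4. The slope read as a pseudo-first-order rate gives the dusk substrate half-life, 330 min; for another flask it is scaled inversely with the reagent charge. The halving count is the asked time over that scaled half-life. My own reckoning gives 0.157 for alpha, 0.470 for gamma, 1.57 for epsilon, 4.70 for beta and 15.7 for theta. The last dusk reading stands at a count of 0.151. Theta therefore lies far beyond anything dusk shows, and the target in theta has time to be consumed by the suspected steps. This reckoning commits to a row that rises, then falls, and gives no height for the top.

5. The forecast differs. It gives 8.000 × 10⁻⁵ M, 6.500 × 10⁻⁴ M, 0.005 M, 0.027 M and 0.13 M, a row that rises all the way, on the ground that “a bimolecular forward step favours concentration”.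

6. The flask gives 7.57 × 10⁻⁵ M, 4.36 × 10⁻⁴ M, 0.00147 M, 0.00238 M and 0.00191 M: the row rises, then falls.

    reagent in the reaction phase + target → over-reacted product (k = 0.0550 M⁻¹ s⁻¹)
    reagent in the reaction phase ⇌ dormant form (K = 0.720, k = 1.80 × 10⁻⁴ s⁻¹)
    substrate + target → side product (k = 0.0350 M⁻¹ s⁻¹)
    substrate + reagent in the reaction phase ⇌ target (K = 72.0 M⁻¹, k = 0.0560 M⁻¹ s⁻¹)
    reagent in the reaction phase ⇌ reagent in the second phase, rate k5*([reagent in the reaction phase] - [reagent in the second phase]/K5) per volume of the first phase (partition coefficient = 1.80, kL = 0.00270 s⁻¹)

Theta ends with substrate at 1.47% and side product at 74.6%. The row turns at 0.096 M, a halving count of 7.52, with beta's 4.70 below it and theta's 15.7 above it. For epsilon, the count of 1.57 puts the substrate at 33.7% of its charge, and the flask epsilon holds 42.0%.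

Readings and results come from a simulation on assumed constants.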